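**Plan**

- Retrosynthesis, last cut first: the isopropenyl group and the CH2CH2CO2Me arm sit on adjacent ring carbons and are read as the two ends of a cleaved 2,2-dimethylcyclohexanone (temporary ring A), so the C(=O)–CMe2 bond of that ring is the final bond to break; the butenolide is detached at its sp2–sp3 bond.
- Core disconnection: in the 6-oxabicyclo[3.2.1]octan-7-one, the lactone O–C bond at the tertiary, isopropenyl-bearing carbon and the ring bond between the quaternary carboxyl-bearing carbon and the neighbouring CH are cut together. This is possible because the carboxyl carbon is 1,3-diaxial to the tertiary C–O carbon across the cyclohexane: a carboxyl-stabilised radical at the quaternary carbon can add to a ring A alkene spanning those two carbons, and its own ester can then trap the cation.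
- Further cuts: ring A–tether sp2–sp3 bond (B-alkyl Suzuki–Miyaura), quaternary carbon–CH2 bond (malonate alkylation), bond between the methyl-bearing stereocentre and the malonate carbon (iridium-catalysed allylic alkylation).
- Forward order: chain built on a malonate (one carboxyl is the traceless radical precursor, the other becomes the lactone); ring A attached; cyclohexane ring B and lactone closed in one cascade; butenolide coupled; ring A opened last to release ester and isopropenyl.
- Stereochemistry: the C-methyl centre comes from the chiral iridium catalyst; the other three centres arise in the cascade, by 1,2-induction from it (allylic strain in a chair), by the cis geometry of the ring A alkene, and by the cis-only lactone bridge.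

Key step: step 8

Assumption: in step 2 the antipode of the phosphoramidite ligand is the one that delivers the (R) configuration at the allylic carbon; both antipodes are commercial and the sense of induction is uniform for alkyl-substituted allyl carbonates.

**Step 1**
Reactants: 1 (E)-but-2-en-1-ol
Product: 2 (E)-but-2-en-1-yl methyl carbonate
Conditions: ClCO2Me, pyridine, CH2Cl2, 0 °C to rt
Reagents that add atoms: methyl chloroformate, COC(=O)Cl
Why: O-acylation of the primary allylic alcohol gives the carbonate leaving group needed for the allylic substitution.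

**Step 2**
Reactants: 2 (E)-but-2-en-1-yl methyl carbonate; 3 tert-butyl methyl propanedioate
Product: 4 1-tert-butyl 3-methyl 2-[(2R)-but-3-en-2-yl]propanedioate (both epimers at the malonate carbon)
Conditions: [Ir(cod)Cl]2 (2 mol %), O,O'-(1,1'-binaphthalene-2,2'-diyl) N,N-bis(1-phenylethyl)phosphoramidite (single antipode, 4 mol %), TBD (8 mol %), THF, rt
Reagents that add atoms: none
Why: Iridium-catalysed asymmetric allylic alkylation (Tsuji–Trost type) under salt-free conditions, in which the cyclometalated iridium–phosphoramidite allyl complex is attacked at its substituted terminus, so the branched product should form with the methyl-bearing centre set by the ligand; the malonate carbon is an irrelevant mixture because it becomes a planar radical in step 8.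

**Step 3**
Reactants: 4 1-tert-butyl 3-methyl 2-[(2R)-but-3-en-2-yl]propanedioate; 5 tert-butyl(2-iodoethoxy)dimethylsilane
Product: 6 1-tert-butyl 3-methyl 2-[(2R)-but-3-en-2-yl]-2-{2-[(tert-butyldimethylsilyl)oxy]ethyl}propanedioate (both epimers at the malonate carbon)
Conditions: NaH, DMF, 0 °C; then 5, 60 °C
Reagents that add atoms: none
Why: Malonate alkylation (SN2 on the primary iodide) builds the fully substituted carbon and installs the two-carbon arm that later carries the butenolide; no controlled stereocentre is created.

**Step 4**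
Reactants: 7 2,2-dimethylcyclohexane-1,3-dione
Product: 8 6,6-dimethyl-5-oxocyclohex-1-en-1-yl trifluoromethanesulfonate
Conditions: KN(SiMe3)2, THF, −78 °C; PhNTf2, −78 to 0 °C; 1 M HCl wash
Reagents that add atoms: N-phenylbis(trifluoromethanesulfonimide), O=S(=O)(N(c1ccccc1)S(=O)(=O)C(F)(F)F)C(F)(F)F
Why: Enolisation of one carbonyl of the symmetrical dione and O-sulfonylation give the vinyl triflate; the gem-dimethyl carbon allows only this enolate and later keeps the ring alkene out of conjugation with the ketone.

**Step 5**
Reactants: 6 1-tert-butyl 3-methyl 2-[(2R)-but-3-en-2-yl]-2-{2-[(tert-butyldimethylsilyl)oxy]ethyl}propanedioate; 8 6,6-dimethyl-5-oxocyclohex-1-en-1-yl trifluoromethanesulfonate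
Product: 10 1-tert-butyl 3-methyl 2-{2-[(tert-butyldimethylsilyl)oxy]ethyl}-2-[(2R)-4-(6,6-dimethyl-5-oxocyclohex-1-en-1-yl)butan-2-yl]propanedioate, via alkylborane 9 (not isolated)
Conditions: 9-BBN, THF, rt; then 8, PdCl2(dppf), AsPh3, Cs2CO3, DMF/H2O, rt
Reagents that add atoms: none
Why: Anti-Markovnikov hydroboration of the terminal alkene followed by B-alkyl Suzuki–Miyaura coupling joins the tether to ring A, since zerovalent palladium inserts into the C–OTf bond far faster than it touches esters, ketone or silyl ether.

**Step 6**
Reactants: 10 1-tert-butyl 3-methyl 2-{2-[(tert-butyldimethylsilyl)oxy]ethyl}-2-[(2R)-4-(6,6-dimethyl-5-oxocyclohex-1-en-1-yl)butan-2-yl]propanedioate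
Product: 11 (3R)-2-(tert-butoxycarbonyl)-2-{2-[(tert-butyldimethylsilyl)oxy]ethyl}-5-(6,6-dimethyl-5-oxocyclohex-1-en-1-yl)-3-methylpentanoic acid (both epimers at C-2)
Conditions: LiOH·H2O, THF/MeOH/H2O, 45 °C; then 1 M HCl, 0 °C
Reagents that add atoms: lithium hydroxide, [Li+].[OH-]
Why: Saponification by acyl–oxygen cleavage removes only the methyl ester because the tert-butyl ester is shielded, so the two carboxyl groups are differentiated chemoselectively.

**Step 7**
Reactants: 11 (3R)-2-(tert-butoxycarbonyl)-2-{2-[(tert-butyldimethylsilyl)oxy]ethyl}-5-(6,6-dimethyl-5-oxocyclohex-1-en-1-yl)-3-methylpentanoic acid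
Product: 12 1-tert-butyl 3-(1,3-dioxoisoindolin-2-yl) 2-{2-[(tert-butyldimethylsilyl)oxy]ethyl}-2-[(2R)-4-(6,6-dimethyl-5-oxocyclohex-1-en-1-yl)butan-2-yl]propanedioate
Conditions: N-hydroxyphthalimide, DIC, DMAP (cat.), CH2Cl2, rt
Reagents that add atoms: N-hydroxyphthalimide, O=C1c2ccccc2C(=O)N1O
Why: Carbodiimide (Steglich-type) esterification converts the acid, which has no alpha-hydrogen and so cannot form a ketene, into the redox-active N-acyloxyphthalimide from which the carboxyl group can leave as CO2.

**Step 8**
Reactants: 12 1-tert-butyl 3-(1,3-dioxoisoindolin-2-yl) 2-{2-[(tert-butyldimethylsilyl)oxy]ethyl}-2-[(2R)-4-(6,6-dimethyl-5-oxocyclohex-1-en-1-yl)butan-2-yl]propanedioate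
Product: 13 (1S,6R,7R,8R)-7-{2-[(tert-butyldimethylsilyl)oxy]ethyl}-2,2,8-trimethyl-11-oxatricyclo[5.3.2.0^{1,6}]dodecane-3,12-dione (trans-decalin-3-one with a gamma-lactone bridge)
Conditions: fac-Ir(ppy)3 (1 mol %), MeCN (0.02 M), blue LEDs (450 nm), rt, degassed
Reagents that add atoms: none
Why: Proposed new method: the photoexcited trivalent iridium complex transfers an electron to the N-acyloxyphthalimide, N–O cleavage and loss of CO2 give the tertiary alpha-(tert-butoxycarbonyl) radical, this adds to the ring A alkene, and the tertiary radical so formed is oxidised by the tetravalent iridium left from the first electron transfer to a cation that the tert-butyl ester carbonyl captures with loss of isobutene (redox-neutral radical-polar crossover); the closest known reaction types are the oxidative radical carbolactonisation of unsaturated malonates with Mn(OAc)3 and the photoredox carbo-oxygenation of alkenes with N-acyloxyphthalimides, the new element being that one malonate carboxyl leaves as the radical precursor while the other is the internal nucleophile. Ring B closes by 6-endo-trig radical attack on the CH terminus of the alkene (5-exo attack would have to make a spiro quaternary carbon next to the gem-dimethyl carbon), and the gamma-lactone closes by attack of the axial ester oxygen on the planar cation across the 1,3-diaxial positions (five-membered, exo to the cationic carbon). The methyl-bearing centre controls the face: in the chair transition state its hydrogen lies in the plane of the ester-conjugated radical (minimal allylic 1,3-strain) and the methyl group is equatorial, anti to the forming bond. At the radical carbon the silyloxyethyl arm should take the equatorial site next to that hydrogen and the flat ester the axial site, at the new CH carbon the ring A methylene is trans to the tether on the cyclic alkene and so ends up cis to the new C–O bond, and the C–O carbon can only form cis to the carboxyl, which together give the trans-fused, lactone-bridged array of the target. The step needs 6-endo over 5-exo closure, an axial ester, and cation capture faster than proton loss; the substitution pattern of the alkene, the size difference between the two radical substituents and the proximity of the axial ester should secure these, and any epimer with an equatorial ester cannot lactonise and would be removed as olefinic material.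

**Step 9**
Reactants: 13 (1S,6R,7R,8R)-7-{2-[(tert-butyldimethylsilyl)oxy]ethyl}-2,2,8-trimethyl-11-oxatricyclo[5.3.2.0^{1,6}]dodecane-3,12-dione
Product: 14 (1S,6R,7R,8R)-7-(2-bromoethyl)-2,2,8-trimethyl-11-oxatricyclo[5.3.2.0^{1,6}]dodecane-3,12-dione
Conditions: Ph3PBr2, CH2Cl2, 0 °C to rt
Reagents that add atoms: triphenylphosphine dibromide, BrP(Br)(c1ccccc1)(c1ccccc1)c1ccccc1
Why: Ph3PBr2 converts the primary silyl ether directly into the bromide through the alkoxyphosphonium salt (Appel-type SN2), which avoids a free alcohol that could translactonise; the hindered ketone and the bridged lactone should be inert under these neutral conditions.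

**Step 10**
Reactants: 15 furan-2(5H)-one
Product: 17 3-bromofuran-2(5H)-one, via dibromide 16 (not isolated)
Conditions: Br2, CH2Cl2, 0 °C to rt; then Et3N, 0 °C
Reagents that add atoms: bromine, BrBr
Why: Bromine addition to the butenolide alkene followed by base-induced loss of HBr (the acidic alpha-hydrogen is removed and the beta-bromide leaves) gives the alpha-bromobutenolide.

**Step 11**
Reactants: 14 (1S,6R,7R,8R)-7-(2-bromoethyl)-2,2,8-trimethyl-11-oxatricyclo[5.3.2.0^{1,6}]dodecane-3,12-dione; 17 3-bromofuran-2(5H)-one
Product: 19 (1S,6R,7R,8R)-2,2,8-trimethyl-7-[2-(2-oxo-2,5-dihydrofuran-3-yl)ethyl]-11-oxatricyclo[5.3.2.0^{1,6}]dodecane-3,12-dione, via alkylzinc bromide 18 (not isolated)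
Conditions: Zn dust, LiCl, THF, 50 °C; then 17, Pd(OAc)2 (2 mol %), SPhos (4 mol %), THF, rt
Reagents that add atoms: none
Why: Zinc insertion into the primary C–Br bond and Negishi coupling with the alpha-bromobutenolide form the sp3–sp2 bond; the alkylzinc tolerates ketone and lactones, and no stereocentre is touched.

**Step 12**
Reactants: 19 (1S,6R,7R,8R)-2,2,8-trimethyl-7-[2-(2-oxo-2,5-dihydrofuran-3-yl)ethyl]-11-oxatricyclo[5.3.2.0^{1,6}]dodecane-3,12-dione
Product: 21 methyl 3-[(1R,2R,5S,8R)-2-methyl-7-oxo-1-[2-(2-oxo-2,5-dihydrofuran-3-yl)ethyl]-5-(prop-1-en-2-yl)-6-oxabicyclo[3.2.1]octan-8-yl]propanoate (CNP0209666.1), via hydroperoxy ketal 20 (not isolated)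
Conditions: 50% aq. H2O2, MeOH, H2SO4 (cat.), rt; extractive removal of excess H2O2; then FeSO4·7H2O, Cu(OAc)2·H2O, MeOH, 0 °C to rt
Reagents that add atoms: hydrogen peroxide, OO; methanol, CO
Why: Perketalisation followed by alkoxy-radical beta-scission: divalent iron cleaves the O–O bond, the alpha-methoxy alkoxy radical fragments towards the gem-dimethyl carbon to give the methyl ester and a tertiary radical, and divalent copper oxidises that radical with loss of a methyl hydrogen (the only beta-hydrogens) to the isopropenyl group, while monovalent copper returns trivalent iron to the divalent state; no cation is formed next to the lactone C–O carbon and no stereocentre is involved.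

**Compound list**

1 | (E)-but-2-en-1-ol | C/C=C/CO | starting material
2 | (E)-but-2-en-1-yl methyl carbonate | C/C=C/COC(=O)OC | intermediate
3 | tert-butyl methyl propanedioate | COC(=O)CC(=O)OC(C)(C)C | starting material
4 | 1-tert-butyl 3-methyl 2-[(2R)-but-3-en-2-yl]propanedioate (both epimers at C-2 of the malonate) | C=C[C@@H](C)C(C(=O)OC)C(=O)OC(C)(C)C | intermediate
5 | tert-butyl(2-iodoethoxy)dimethylsilane | ICCO[Si](C)(C)C(C)(C)C | starting material
6 | 1-tert-butyl 3-methyl 2-[(2R)-but-3-en-2-yl]-2-{2-[(tert-butyldimethylsilyl)oxy]ethyl}propanedioate (both epimers at C-2) | C=C[C@@H](C)C(CCO[Si](C)(C)C(C)(C)C)(C(=O)OC)C(=O)OC(C)(C)C | intermediate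
7 | 2,2-dimethylcyclohexane-1,3-dione | CC1(C)C(=O)CCCC1=O | starting material
8 | 6,6-dimethyl-5-oxocyclohex-1-en-1-yl trifluoromethanesulfonate | CC1(C)C(=O)CCC=C1OS(=O)(=O)C(F)(F)F | intermediate
9 | B-alkyl-9-borabicyclo[3.3.1]nonane from 6 (boron on the former terminal alkene carbon) | B1(CC[C@@H](C)C(CCO[Si](C)(C)C(C)(C)C)(C(=O)OC)C(=O)OC(C)(C)C)C2CCCC1CCC2 | intermediate
10 | 1-tert-butyl 3-methyl 2-{2-[(tert-butyldimethylsilyl)oxy]ethyl}-2-[(2R)-4-(6,6-dimethyl-5-oxocyclohex-1-en-1-yl)butan-2-yl]propanedioate (both epimers at C-2) | O=C1CCC=C(CC[C@@H](C)C(CCO[Si](C)(C)C(C)(C)C)(C(=O)OC)C(=O)OC(C)(C)C)C1(C)C | intermediate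
11 | (3R)-2-(tert-butoxycarbonyl)-2-{2-[(tert-butyldimethylsilyl)oxy]ethyl}-5-(6,6-dimethyl-5-oxocyclohex-1-en-1-yl)-3-methylpentanoic acid (both epimers at C-2) | O=C1CCC=C(CC[C@@H](C)C(CCO[Si](C)(C)C(C)(C)C)(C(=O)O)C(=O)OC(C)(C)C)C1(C)C | intermediate
12 | 1-tert-butyl 3-(1,3-dioxoisoindolin-2-yl) 2-{2-[(tert-butyldimethylsilyl)oxy]ethyl}-2-[(2R)-4-(6,6-dimethyl-5-oxocyclohex-1-en-1-yl)butan-2-yl]propanedioate (both epimers at C-2) | O=C1CCC=C(CC[C@@H](C)C(CCO[Si](C)(C)C(C)(C)C)(C(=O)ON2C(=O)c3ccccc3C2=O)C(=O)OC(C)(C)C)C1(C)C | intermediate
13 | (1S,6R,7R,8R)-7-{2-[(tert-butyldimethylsilyl)oxy]ethyl}-2,2,8-trimethyl-11-oxatricyclo[5.3.2.0^{1,6}]dodecane-3,12-dione | CC3(C)[C@@]12CC[C@@H](C)[C@@](CCO[Si](C)(C)C(C)(C)C)(C(=O)O1)[C@H]2CCC3=O | intermediate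
14 | (1S,6R,7R,8R)-7-(2-bromoethyl)-2,2,8-trimethyl-11-oxatricyclo[5.3.2.0^{1,6}]dodecane-3,12-dione | CC3(C)[C@@]12CC[C@@H](C)[C@@](CCBr)(C(=O)O1)[C@H]2CCC3=O | intermediate
15 | furan-2(5H)-one | O=C1OCC=C1 | starting material
16 | trans-3,4-dibromodihydrofuran-2(3H)-one (racemic) | O=C1OCC(Br)C1Br | intermediate
17 | 3-bromofuran-2(5H)-one | O=C1OCC=C1Br | intermediate
18 | bromido{2-[(1S,6R,7R,8R)-2,2,8-trimethyl-3,12-dioxo-11-oxatricyclo[5.3.2.0^{1,6}]dodecan-7-yl]ethyl}zinc | CC3(C)[C@@]12CC[C@@H](C)[C@@](CC[Zn]Br)(C(=O)O1)[C@H]2CCC3=O | intermediate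
19 | (1S,6R,7R,8R)-2,2,8-trimethyl-7-[2-(2-oxo-2,5-dihydrofuran-3-yl)ethyl]-11-oxatricyclo[5.3.2.0^{1,6}]dodecane-3,12-dione | CC3(C)[C@@]12CC[C@@H](C)[C@@](CCC4=CCOC4=O)(C(=O)O1)[C@H]2CCC3=O | intermediate
20 | (1S,6R,7R,8R)-3-hydroperoxy-3-methoxy-2,2,8-trimethyl-7-[2-(2-oxo-2,5-dihydrofuran-3-yl)ethyl]-11-oxatricyclo[5.3.2.0^{1,6}]dodecan-12-one (both epimers at C-3) | CC3(C)[C@@]12CC[C@@H](C)[C@@](CCC4=CCOC4=O)(C(=O)O1)[C@H]2CCC3(OC)OO | intermediate
21 | methyl 3-[(1R,2R,5S,8R)-2-methyl-7-oxo-1-[2-(2-oxo-2,5-dihydrofuran-3-yl)ethyl]-5-(prop-1-en-2-yl)-6-oxabicyclo[3.2.1]octan-8-yl]propanoate (CNP0209666.1) | C=C(C)[C@@]12CC[C@@H](C)[C@@](CCC3=CCOC3=O)(C(=O)O1)[C@H]2CCC(=O)OC | target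

**Step count and risks**

Total step count: 12. Longest linear sequence: 10 (steps 1, 2, 3, 5, 6, 7, 8, 9, 11, 12).

Steps most likely to fail:

1. Step 8. The tertiary radical may be reduced before it cyclises, the radical carbon may add with the ester equatorial so that lactonisation is impossible, or the tertiary cation may lose a proton faster than the ester captures it. The fallback uses known chemistry and sets out from acid 11. Iododecarboxylation with PhI(OAc)2 and I2 under visible-light irradiation would give tert-butyl (3R)-2-{2-[(tert-butyldimethylsilyl)oxy]ethyl}-5-(6,6-dimethyl-5-oxocyclohex-1-en-1-yl)-2-iodo-3-methylpentanoate F1. Heating F1 in benzene with catalytic (Bu3Sn)2 under irradiation (iodine-atom-transfer radical cyclisation) would move the iodine to the ring-fusion carbon by the same 6-endo closure. The tertiary iodide so formed would lactonise in the same flask with loss of isobutene and hydrogen iodide, and the route is rejoined at 13.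

2. Step 12. Perketalisation of the ketone next to the gem-dimethyl carbon may stall, or the hydroperoxide may rearrange under acid before the metal salts are added. The fallback sets out from 19. Baeyer–Villiger oxidation with mCPBA and NaHCO3 in CH2Cl2 would insert oxygen between the carbonyl and the gem-dimethyl carbon to give the seven-membered lactone (1S,7R,8R,9R)-2,2,9-trimethyl-8-[2-(2-oxo-2,5-dihydrofuran-3-yl)ethyl]-3,12-dioxatricyclo[6.3.2.0^{1,7}]tridecane-4,13-dione F2. Treating F2 with TsOH·H2O in methanol would open it by alkyl–oxygen cleavage with loss of a methyl proton and esterify the liberated acid, arriving at 21.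

3. Step 3. SN2 attack of the hindered, secondary-alkyl-substituted malonate anion on the beta-silyloxy iodide may be slow, with elimination of HI from 5 taking over. The fallback sets out from 3 and inverts the order of the two C–C bond formations. Alkylation of 3 with 5 (NaH, THF/DMF) at the unhindered stage would give 1-tert-butyl 3-methyl 2-{2-[(tert-butyldimethylsilyl)oxy]ethyl}propanedioate F3. F3 would then serve as the nucleophile in the iridium-catalysed allylic alkylation of 2 under the conditions of step 2, which forms the quaternary carbon and the methyl-bearing centre together and returns to the route at 6.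

**Further compounds**

F1 | step 8 | tert-butyl (3R)-2-{2-[(tert-butyldimethylsilyl)oxy]ethyl}-5-(6,6-dimethyl-5-oxocyclohex-1-en-1-yl)-2-iodo-3-methylpentanoate (both epimers at C-2) | O=C1CCC=C(CC[C@@H](C)C(I)(CCO[Si](C)(C)C(C)(C)C)C(=O)OC(C)(C)C)C1(C)C
F2 | step 12 | (1S,7R,8R,9R)-2,2,9-trimethyl-8-[2-(2-oxo-2,5-dihydrofuran-3-yl)ethyl]-3,12-dioxatricyclo[6.3.2.0^{1,7}]tridecane-4,13-dione | CC3(C)[C@@]12CC[C@@H](C)[C@@](CCC4=CCOC4=O)(C(=O)O1)[C@H]2CCC(=O)O3
F3 | step 3 | 1-tert-butyl 3-methyl 2-{2-[(tert-butyldimethylsilyl)oxy]ethyl}propanedioate (racemic) | COC(=O)C(CCO[Si](C)(C)C(C)(C)C)C(=O)OC(C)(C)C
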